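**Strategy.** Siphonein is cut at C11=C12 into a C25 ylide carrying the ε-ring and an aldehyde carrying ring A, the 8-ketone and the 19-ester. Ring A (C1–C6) is built, not bought. Its tetrasubstituted C5=C6 olefin, which sits next to the C1 gem-dimethyl carbon and carries the C7–C8 arm on C6, is made by ring-closing enyne metathesis of an acyclic 1,7-enyne. The single stereocentre of that enyne (C3) comes from (R)-epichlorohydrin. In one operation the alkyne carbon becomes C6, the methallyl carbon becomes C5, and the methylene shed by the olefin reappears as C8 of a vinyl group, the future ketone carbon. A Morita–Baylis–Hillman/allylic bromide sequence then sets the 9E acyloxymethyl enone.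

Key step: step 6

Assumption: (R)-α-ionone 24 of high enantiomeric purity is taken as a purchasable (natural-grade) material; the other starting materials are catalogue compounds.

**Ring A and the left-hand aldehyde**

Step 1
Reactants: 1 (R)-epichlorohydrin; 2 isopropenylmagnesium bromide
Product: 4 (2R)-2-(2-methylprop-2-en-1-yl)oxirane, via chlorohydrin 3 (not isolated)
Conditions: CuI (5 mol %), THF, −40 °C; crude 3, powdered NaOH, Et2O, rt
Reagents that add atoms: none
Why: Copper-catalysed Grignard opening of the epoxide at its CH2 terminus, then Williamson closure onto the chloromethyl carbon, transposes the epoxide without touching the stereocentre, so the (R)-centre of 1 becomes C3 of ring A.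

Step 2
Reactants: 4 (2R)-2-(2-methylprop-2-en-1-yl)oxirane; 5 isobutyronitrile
Product: 6 (4R)-4-hydroxy-2,2,6-trimethylhept-6-enenitrile
Conditions: LDA, THF, −78 °C; then 4, −78 °C → rt
Reagents that add atoms: none
Why: The nitrile-stabilised tertiary carbanion opens the monosubstituted epoxide at the unhindered CH2 (SN2) and so creates the quaternary gem-dimethyl carbon C1; C3 is not involved.

Step 3
Reactants: 6 (4R)-4-hydroxy-2,2,6-trimethylhept-6-enenitrile
Product: 7 (4R)-4-[(tert-butyldimethylsilyl)oxy]-2,2,6-trimethylhept-6-enenitrile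
Conditions: TBSCl, imidazole, DMF, rt
Reagents that add atoms: tert-butyldimethylsilyl chloride, CC(C)(C)[Si](C)(C)Cl
Why: Standard silylation of a secondary alcohol; the ether prevents lactol formation in step 4 and is removed together with the acetal in step 14.

Step 4
Reactants: 7 (4R)-4-[(tert-butyldimethylsilyl)oxy]-2,2,6-trimethylhept-6-enenitrile
Product: 8 (4R)-4-[(tert-butyldimethylsilyl)oxy]-2,2,6-trimethylhept-6-enal
Conditions: DIBAL-H (i-Bu2AlH), toluene, −78 → 0 °C; aq. Rochelle salt, then wet silica gel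
Reagents that add atoms: water, O
Why: One hydride adds to the hindered tertiary nitrile and the N-aluminio imine is hydrolysed on work-up to a neopentyl aldehyde that cannot enolise.

Step 5
Reactants: 8 (4R)-4-[(tert-butyldimethylsilyl)oxy]-2,2,6-trimethylhept-6-enal; 9 dimethyl (1-diazo-2-oxopropyl)phosphonate (Ohira–Bestmann reagent)
Product: 10 tert-butyl{[(4R)-2,6,6-trimethyloct-1-en-7-yn-4-yl]oxy}dimethylsilane
Conditions: K2CO3, MeOH, 0 °C → rt
Reagents that add atoms: none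
Why: Seyferth–Gilbert homologation in the Ohira–Bestmann form suits a non-enolisable aldehyde; the new alkyne carbon is C7.

Step 6
Reactants: 10 tert-butyl{[(4R)-2,6,6-trimethyloct-1-en-7-yn-4-yl]oxy}dimethylsilane
Product: 11 tert-butyl{[(1R)-4-ethenyl-3,5,5-trimethylcyclohex-3-en-1-yl]oxy}dimethylsilane
Conditions: second-generation Hoveyda–Grubbs catalyst (10 mol %), toluene (0.005 M), 80 °C, argon
Reagents that add atoms: none
Why: Ring-closing enyne metathesis: a ruthenium methylidene adds across the terminal alkyne to place the carbene on C6, and this vinylcarbene then engages the tethered 2-methylallyl olefin in a [2+2] cycloaddition/cycloreversion that forms the C5=C6 double bond and hands the olefin's methylene back to ruthenium, from where it becomes C8 of the vinyl group of the next molecule (the ene-first order leads to the same product). The closest known reaction type is the ruthenium-catalysed exo enyne ring closure of 1,7-enynes to 1-vinylcyclohexenes, which is documented for 1,1-disubstituted olefins. Ring A closes in the six-membered exo mode, with C6 in the ring and C7 outside it. No stereocentre is created, and C3, set in step 1, is remote from the reacting carbons and untouched. The step needs exo over 7-endo closure and cyclisation over alkyne oligomerisation; ring size, the Thorpe–Ingold effect of the C1 gem-dimethyl group and high dilution should secure this, and the silyl ether is the only other functional group. The accepted risk is the steric load of a tetrasubstituted olefin formed beside a quaternary carbon.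

Step 7
Reactants: 11 tert-butyl{[(1R)-4-ethenyl-3,5,5-trimethylcyclohex-3-en-1-yl]oxy}dimethylsilane
Product: 13 2-[(4R)-4-[(tert-butyldimethylsilyl)oxy]-2,6,6-trimethylcyclohex-1-en-1-yl]ethan-1-ol, via B-alkyl-9-BBN adduct 12 (not isolated)
Conditions: 9-BBN, THF, 0 °C → rt; then NaOH, H2O2, 0 °C
Reagents that add atoms: 9-borabicyclo[3.3.1]nonane, [H]B1C2CCCC1CCC2 (its boron stays only in 12); hydrogen peroxide, OO
Why: Hydroboration–oxidation: the bulky borane adds anti-Markovnikov to the monosubstituted vinyl terminus only, the tetrasubstituted ring olefin being inert, and oxidation places the hydroxyl on C8.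

Step 8
Reactants: 13 2-[(4R)-4-[(tert-butyldimethylsilyl)oxy]-2,6,6-trimethylcyclohex-1-en-1-yl]ethan-1-ol
Product: 14 [(4R)-4-[(tert-butyldimethylsilyl)oxy]-2,6,6-trimethylcyclohex-1-en-1-yl]acetaldehyde
Conditions: Dess–Martin periodinane, NaHCO3, CH2Cl2, 0 °C
Reagents that add atoms: none
Why: Buffered Dess–Martin oxidation gives the β,γ-unsaturated aldehyde; conjugation would require an exocyclic olefin beside the gem-dimethyl group and is not expected.

Step 9
Reactants: 14 [(4R)-4-[(tert-butyldimethylsilyl)oxy]-2,6,6-trimethylcyclohex-1-en-1-yl]acetaldehyde; 15 vinylmagnesium bromide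
Product: 16 1-[(4R)-4-[(tert-butyldimethylsilyl)oxy]-2,6,6-trimethylcyclohex-1-en-1-yl]but-3-en-2-ol (C2 epimers)
Conditions: THF, −78 °C
Reagents that add atoms: none
Why: Grignard 1,2-addition at low temperature outruns enolisation; the new carbinol centre (C8) forms as epimers and is erased in step 10.

Step 10
Reactants: 16 1-[(4R)-4-[(tert-butyldimethylsilyl)oxy]-2,6,6-trimethylcyclohex-1-en-1-yl]but-3-en-2-ol
Product: 17 1-[(4R)-4-[(tert-butyldimethylsilyl)oxy]-2,6,6-trimethylcyclohex-1-en-1-yl]but-3-en-2-one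
Conditions: Dess–Martin periodinane, NaHCO3, CH2Cl2, 0 °C; used at once
Reagents that add atoms: none
Why: Mild oxidation of the allylic alcohol gives the vinyl ketone that carries C8 as the carbonyl and C9/C19 as the olefin.

Step 11
Reactants: 17 1-[(4R)-4-[(tert-butyldimethylsilyl)oxy]-2,6,6-trimethylcyclohex-1-en-1-yl]but-3-en-2-one; 18 2,2-dimethoxyacetaldehyde (60 % in water)
Product: 19 1-[(4R)-4-[(tert-butyldimethylsilyl)oxy]-2,6,6-trimethylcyclohex-1-en-1-yl]-4-hydroxy-5,5-dimethoxy-3-methylidenepentan-2-one (C4 epimers)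
Conditions: DABCO (1 equiv), 1,4-dioxane/H2O, rt
Reagents that add atoms: none
Why: Morita–Baylis–Hillman reaction: DABCO adds to the unsubstituted β-carbon (C19), the enolate adds to the electrophilic, non-enolisable aldehyde (C10) and elimination returns the amine; the carbinol epimers converge in step 12.

Step 12
Reactants: 19 1-[(4R)-4-[(tert-butyldimethylsilyl)oxy]-2,6,6-trimethylcyclohex-1-en-1-yl]-4-hydroxy-5,5-dimethoxy-3-methylidenepentan-2-one
Product: 20 (3Z)-3-(bromomethyl)-1-[(4R)-4-[(tert-butyldimethylsilyl)oxy]-2,6,6-trimethylcyclohex-1-en-1-yl]-5,5-dimethoxypent-3-en-2-one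
Conditions: NBS, Me2S, CH2Cl2, 0 °C (reagent pre-formed); then 19, −20 → 0 °C
Reagents that add atoms: N-bromosuccinimide, O=C1CCC(=O)N1Br
Why: Corey–Kim activation of the allylic alcohol and SN2′ attack of bromide on the methylene terminus should give the trisubstituted enone with the acetal carbon trans to the ketone, which is the C9=C10 geometry of the target.

Step 13
Reactants: 20 (3Z)-3-(bromomethyl)-1-[(4R)-4-[(tert-butyldimethylsilyl)oxy]-2,6,6-trimethylcyclohex-1-en-1-yl]-5,5-dimethoxypent-3-en-2-one; 21 (2E)-dodec-2-enoic acid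
Product: 22 (2E)-2-{[(4R)-4-[(tert-butyldimethylsilyl)oxy]-2,6,6-trimethylcyclohex-1-en-1-yl]acetyl}-4,4-dimethoxybut-2-en-1-yl (2E)-dodec-2-enoate
Conditions: K2CO3, DMF, 0 °C → rt
Reagents that add atoms: none
Why: SN2 alkylation of the carboxylate by the primary allylic bromide installs the C19 ester with the olefin geometry retained.

Step 14
Reactants: 22 (2E)-2-{[(4R)-4-[(tert-butyldimethylsilyl)oxy]-2,6,6-trimethylcyclohex-1-en-1-yl]acetyl}-4,4-dimethoxybut-2-en-1-yl (2E)-dodec-2-enoate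
Product: 23 (2E)-2-{[(4R)-4-hydroxy-2,6,6-trimethylcyclohex-1-en-1-yl]acetyl}-4-oxobut-2-en-1-yl (2E)-dodec-2-enoate
Conditions: 1 M HCl/THF (1:2), rt
Reagents that add atoms: water, O
Why: Dilute aqueous acid hydrolyses the dimethyl acetal and the silyl ether in one operation, while the allylic ester and the E-configured enedione should persist.

**ε-Ring half**

Step 15
Reactants: 24 (R)-α-ionone; 25 triethyl phosphonoacetate
Product: 26 ethyl (2E,4E)-3-methyl-5-[(1R)-2,6,6-trimethylcyclohex-2-en-1-yl]penta-2,4-dienoate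
Conditions: NaH, THF, 0 → 50 °C
Reagents that add atoms: none
Why: Horner–Wadsworth–Emmons olefination of the methyl ketone should be mainly E-selective (any 2Z isomer is removed by chromatography), and the weakly basic phosphonate anion should leave C6′ intact.

Step 16
Reactants: 26 ethyl (2E,4E)-3-methyl-5-[(1R)-2,6,6-trimethylcyclohex-2-en-1-yl]penta-2,4-dienoate
Product: 27 ethyl (2E,4E)-3-methyl-5-[(1R)-2,6,6-trimethyl-4-oxocyclohex-2-en-1-yl]penta-2,4-dienoate
Conditions: t-BuOOH, Rh2(cap)4 (dirhodium tetracaprolactamate, 1 mol %), K2CO3, CH2Cl2, rt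
Reagents that add atoms: tert-butyl hydroperoxide, CC(C)(C)OO
Why: Allylic oxidation by tert-butylperoxyl radicals should attack the ring CH2 (C3′), the only unhindered secondary allylic position; the doubly allylic C6′–H is shielded by the gem-dimethyl group and the dienoate is electron-poor.

Step 17
Reactants: 27 ethyl (2E,4E)-3-methyl-5-[(1R)-2,6,6-trimethyl-4-oxocyclohex-2-en-1-yl]penta-2,4-dienoate
Product: 28 ethyl (2E,4E)-5-[(1R,4R)-4-hydroxy-2,6,6-trimethylcyclohex-2-en-1-yl]-3-methylpenta-2,4-dienoate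
Conditions: (S)-2-methyl-CBS-oxazaborolidine, catecholborane, toluene, −78 °C
Reagents that add atoms: none
Why: Corey–Bakshi–Shibata reduction is chemoselective for the ketone, and with the alkenyl branch as the large group the catalyst should direct hydride to the face that gives the 4R alcohol (C3′), trans to the side chain, under reagent control.

Step 18
Reactants: 28 ethyl (2E,4E)-5-[(1R,4R)-4-hydroxy-2,6,6-trimethylcyclohex-2-en-1-yl]-3-methylpenta-2,4-dienoate
Product: 29 (1R,4R)-4-[(1E,3E)-5-hydroxy-3-methylpenta-1,3-dien-1-yl]-3,5,5-trimethylcyclohex-2-en-1-ol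
Conditions: DIBAL-H (i-Bu2AlH, 3.5 equiv), CH2Cl2, −78 °C
Reagents that add atoms: none
Why: DIBAL reduces the conjugated ester to the primary dienylic alcohol by 1,2-delivery without touching the diene.

Step 19
Reactants: 29 (1R,4R)-4-[(1E,3E)-5-hydroxy-3-methylpenta-1,3-dien-1-yl]-3,5,5-trimethylcyclohex-2-en-1-ol
Product: 30 {(2E,4E)-5-[(1R,4R)-4-hydroxy-2,6,6-trimethylcyclohex-2-en-1-yl]-3-methylpenta-2,4-dien-1-yl}triphenylphosphonium bromide
Conditions: PPh3·HBr, MeOH, 0 °C → rt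
Reagents that add atoms: triphenylphosphine hydrobromide, [Br-].[PH+](c1ccccc1)(c1ccccc1)c1ccccc1
Why: The primary dienylic alcohol ionises to a pentadienyl cation that PPh3 captures at the terminal carbon; the ring secondary allylic alcohol should ionise far more slowly.

Step 20
Reactants: 30 {(2E,4E)-5-[(1R,4R)-4-hydroxy-2,6,6-trimethylcyclohex-2-en-1-yl]-3-methylpenta-2,4-dien-1-yl}triphenylphosphonium bromide; 31 (2E,4E,6E)-2,7-dimethylocta-2,4,6-trienedial
Product: 32 (2E,4E,6E,8E,10E,12E)-13-[(1R,4R)-4-hydroxy-2,6,6-trimethylcyclohex-2-en-1-yl]-2,7,11-trimethyltrideca-2,4,6,8,10,12-hexaenal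
Conditions: NaOMe, MeOH/CH2Cl2, 0 °C, 31 in excess (3 equiv); then I2 (cat.), CH2Cl2, rt
Reagents that add atoms: none
Why: Wittig mono-olefination of the symmetrical dialdehyde used in excess forms C11′=C12′, and iodine-catalysed equilibration should bring the new double bond to E.

Step 21
Reactants: 32 (2E,4E,6E,8E,10E,12E)-13-[(1R,4R)-4-hydroxy-2,6,6-trimethylcyclohex-2-en-1-yl]-2,7,11-trimethyltrideca-2,4,6,8,10,12-hexaenal
Product: 33 (1R,4R)-4-[(1E,3E,5E,7E,9E,11E)-13-hydroxy-3,7,12-trimethyltrideca-1,3,5,7,9,11-hexaen-1-yl]-3,5,5-trimethylcyclohex-2-en-1-ol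
Conditions: NaBH4, EtOH/THF, 0 °C
Reagents that add atoms: none
Why: Borohydride reduces the polyenal by 1,2-addition to the primary allylic alcohol.

Step 22
Reactants: 33 (1R,4R)-4-[(1E,3E,5E,7E,9E,11E)-13-hydroxy-3,7,12-trimethyltrideca-1,3,5,7,9,11-hexaen-1-yl]-3,5,5-trimethylcyclohex-2-en-1-ol
Product: 34 {(2E,4E,6E,8E,10E,12E)-13-[(1R,4R)-4-hydroxy-2,6,6-trimethylcyclohex-2-en-1-yl]-2,7,11-trimethyltrideca-2,4,6,8,10,12-hexaen-1-yl}triphenylphosphonium bromide
Conditions: PPh3·HBr, MeOH/CH2Cl2, 0 °C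
Reagents that add atoms: triphenylphosphine hydrobromide, [Br-].[PH+](c1ccccc1)(c1ccccc1)c1ccccc1
Why: As in step 19, the polyenylic alcohol ionises readily and the cation is trapped by PPh3 at the primary terminus (C12).

**Union**

Step 23
Reactants: 23 (2E)-2-{[(4R)-4-hydroxy-2,6,6-trimethylcyclohex-1-en-1-yl]acetyl}-4-oxobut-2-en-1-yl (2E)-dodec-2-enoate; 34 C25 phosphonium bromide
Product: 35 siphonein, (3R,3′R,6′R)-3,3′-dihydroxy-8-oxo-7,8-dihydro-β,ε-caroten-19-yl (2E)-dodec-2-enoate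
Conditions: 1,2-epoxybutane, 50 °C, argon, dark; then brief heating in EtOAc
Reagents that add atoms: none
Why: Wittig olefination under Buddrus conditions: the epoxide scavenges HBr and generates the ylide at low stationary concentration without added base, so the free hydroxyls, the C19 ester and the acidic C7 methylene should survive while the aldehyde reacts in preference to the ketone; any 11Z isomer is expected to equilibrate thermally to all-E.

**Compound list**

1 | (R)-epichlorohydrin | ClC[C@H]1CO1 | starting material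
2 | isopropenylmagnesium bromide | C=C(C)[Mg]Br | starting material
3 | (2R)-1-chloro-4-methylpent-4-en-2-ol | ClC[C@H](O)CC(C)=C | intermediate
4 | (2R)-2-(2-methylprop-2-en-1-yl)oxirane | C=C(C)C[C@@H]1CO1 | intermediate
5 | isobutyronitrile | CC(C)C#N | starting material
6 | (4R)-4-hydroxy-2,2,6-trimethylhept-6-enenitrile | C=C(C)C[C@@H](O)CC(C)(C)C#N | intermediate
7 | (4R)-4-[(tert-butyldimethylsilyl)oxy]-2,2,6-trimethylhept-6-enenitrile | C=C(C)C[C@@H](O[Si](C)(C)C(C)(C)C)CC(C)(C)C#N | intermediate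
8 | (4R)-4-[(tert-butyldimethylsilyl)oxy]-2,2,6-trimethylhept-6-enal | C=C(C)C[C@@H](O[Si](C)(C)C(C)(C)C)CC(C)(C)C=O | intermediate
9 | dimethyl (1-diazo-2-oxopropyl)phosphonate | CC(=O)C(=[N+]=[N-])P(=O)(OC)OC | starting material
10 | tert-butyl{[(4R)-2,6,6-trimethyloct-1-en-7-yn-4-yl]oxy}dimethylsilane | C=C(C)C[C@@H](O[Si](C)(C)C(C)(C)C)CC(C)(C)C#C | intermediate
11 | tert-butyl{[(1R)-4-ethenyl-3,5,5-trimethylcyclohex-3-en-1-yl]oxy}dimethylsilane | C=CC1=C(C)C[C@@H](O[Si](C)(C)C(C)(C)C)CC1(C)C | intermediate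
12 | 9-{2-[(4R)-4-[(tert-butyldimethylsilyl)oxy]-2,6,6-trimethylcyclohex-1-en-1-yl]ethyl}-9-borabicyclo[3.3.1]nonane | B1(CCC2=C(C)C[C@@H](O[Si](C)(C)C(C)(C)C)CC2(C)C)C2CCCC1CCC2 | intermediate
13 | 2-[(4R)-4-[(tert-butyldimethylsilyl)oxy]-2,6,6-trimethylcyclohex-1-en-1-yl]ethan-1-ol | OCCC1=C(C)C[C@@H](O[Si](C)(C)C(C)(C)C)CC1(C)C | intermediate
14 | [(4R)-4-[(tert-butyldimethylsilyl)oxy]-2,6,6-trimethylcyclohex-1-en-1-yl]acetaldehyde | O=CCC1=C(C)C[C@@H](O[Si](C)(C)C(C)(C)C)CC1(C)C | intermediate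
15 | vinylmagnesium bromide | C=C[Mg]Br | starting material
16 | 1-[(4R)-4-[(tert-butyldimethylsilyl)oxy]-2,6,6-trimethylcyclohex-1-en-1-yl]but-3-en-2-ol (C2 epimers) | C=CC(O)CC1=C(C)C[C@@H](O[Si](C)(C)C(C)(C)C)CC1(C)C | intermediate
17 | 1-[(4R)-4-[(tert-butyldimethylsilyl)oxy]-2,6,6-trimethylcyclohex-1-en-1-yl]but-3-en-2-one | C=CC(=O)CC1=C(C)C[C@@H](O[Si](C)(C)C(C)(C)C)CC1(C)C | intermediate
18 | 2,2-dimethoxyacetaldehyde | COC(OC)C=O | starting material
19 | 1-[(4R)-4-[(tert-butyldimethylsilyl)oxy]-2,6,6-trimethylcyclohex-1-en-1-yl]-4-hydroxy-5,5-dimethoxy-3-methylidenepentan-2-one (C4 epimers) | COC(OC)C(O)C(=C)C(=O)CC1=C(C)C[C@@H](O[Si](C)(C)C(C)(C)C)CC1(C)C | intermediate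
20 | (3Z)-3-(bromomethyl)-1-[(4R)-4-[(tert-butyldimethylsilyl)oxy]-2,6,6-trimethylcyclohex-1-en-1-yl]-5,5-dimethoxypent-3-en-2-one | BrC\C(=C/C(OC)OC)C(=O)CC1=C(C)C[C@@H](O[Si](C)(C)C(C)(C)C)CC1(C)C | intermediate
21 | (2E)-dodec-2-enoic acid | CCCCCCCCC/C=C/C(=O)O | starting material
22 | (2E)-2-{[(4R)-4-[(tert-butyldimethylsilyl)oxy]-2,6,6-trimethylcyclohex-1-en-1-yl]acetyl}-4,4-dimethoxybut-2-en-1-yl (2E)-dodec-2-enoate | CCCCCCCCC/C=C/C(=O)OC\C(=C/C(OC)OC)C(=O)CC1=C(C)C[C@@H](O[Si](C)(C)C(C)(C)C)CC1(C)C | intermediate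
23 | (2E)-2-{[(4R)-4-hydroxy-2,6,6-trimethylcyclohex-1-en-1-yl]acetyl}-4-oxobut-2-en-1-yl (2E)-dodec-2-enoate | CCCCCCCCC/C=C/C(=O)OC\C(=C/C=O)C(=O)CC1=C(C)C[C@@H](O)CC1(C)C | intermediate
24 | (R)-α-ionone, (3E)-4-[(1R)-2,6,6-trimethylcyclohex-2-en-1-yl]but-3-en-2-one | CC(=O)/C=C/[C@H]1C(C)=CCCC1(C)C | starting material
25 | triethyl phosphonoacetate | CCOC(=O)CP(=O)(OCC)OCC | starting material
26 | ethyl (2E,4E)-3-methyl-5-[(1R)-2,6,6-trimethylcyclohex-2-en-1-yl]penta-2,4-dienoate | CCOC(=O)/C=C(C)/C=C/[C@H]1C(C)=CCCC1(C)C | intermediate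
27 | ethyl (2E,4E)-3-methyl-5-[(1R)-2,6,6-trimethyl-4-oxocyclohex-2-en-1-yl]penta-2,4-dienoate | CCOC(=O)/C=C(C)/C=C/[C@H]1C(C)=CC(=O)CC1(C)C | intermediate
28 | ethyl (2E,4E)-5-[(1R,4R)-4-hydroxy-2,6,6-trimethylcyclohex-2-en-1-yl]-3-methylpenta-2,4-dienoate | CCOC(=O)/C=C(C)/C=C/[C@H]1C(C)=C[C@H](O)CC1(C)C | intermediate
29 | (1R,4R)-4-[(1E,3E)-5-hydroxy-3-methylpenta-1,3-dien-1-yl]-3,5,5-trimethylcyclohex-2-en-1-ol | OC/C=C(C)/C=C/[C@H]1C(C)=C[C@H](O)CC1(C)C | intermediate
30 | {(2E,4E)-5-[(1R,4R)-4-hydroxy-2,6,6-trimethylcyclohex-2-en-1-yl]-3-methylpenta-2,4-dien-1-yl}triphenylphosphonium bromide | c1ccccc1[P+](c1ccccc1)(c1ccccc1)C/C=C(C)/C=C/[C@H]1C(C)=C[C@H](O)CC1(C)C.[Br-] | intermediate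
31 | (2E,4E,6E)-2,7-dimethylocta-2,4,6-trienedial | O=C/C(C)=C/C=C/C=C(C)/C=O | starting material
32 | (2E,4E,6E,8E,10E,12E)-13-[(1R,4R)-4-hydroxy-2,6,6-trimethylcyclohex-2-en-1-yl]-2,7,11-trimethyltrideca-2,4,6,8,10,12-hexaenal | O=C/C(C)=C/C=C/C=C(C)/C=C/C=C(C)/C=C/[C@H]1C(C)=C[C@H](O)CC1(C)C | intermediate
33 | (1R,4R)-4-[(1E,3E,5E,7E,9E,11E)-13-hydroxy-3,7,12-trimethyltrideca-1,3,5,7,9,11-hexaen-1-yl]-3,5,5-trimethylcyclohex-2-en-1-ol | OC/C(C)=C/C=C/C=C(C)/C=C/C=C(C)/C=C/[C@H]1C(C)=C[C@H](O)CC1(C)C | intermediate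
34 | {(2E,4E,6E,8E,10E,12E)-13-[(1R,4R)-4-hydroxy-2,6,6-trimethylcyclohex-2-en-1-yl]-2,7,11-trimethyltrideca-2,4,6,8,10,12-hexaen-1-yl}triphenylphosphonium bromide | c1ccccc1[P+](c1ccccc1)(c1ccccc1)C/C(C)=C/C=C/C=C(C)/C=C/C=C(C)/C=C/[C@H]1C(C)=C[C@H](O)CC1(C)C.[Br-] | intermediate
35 | siphonein, (3R,3′R,6′R)-3,3′-dihydroxy-8-oxo-7,8-dihydro-β,ε-caroten-19-yl (2E)-dodec-2-enoate | CCCCCCCCC/C=C/C(=O)OC\C(=C/C=C/C(C)=C/C=C/C=C(C)/C=C/C=C(C)/C=C/[C@H]1C(C)=C[C@H](O)CC1(C)C)C(=O)CC1=C(C)C[C@@H](O)CC1(C)C | target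

**Count and risks**

Total steps: 23. Longest linear sequence: 15 steps (steps 1–14, then step 23).

Steps most likely to fail:

1. Step 6. The ruthenium carbene may fail to engage the neopentyl alkyne or the 1,1-disubstituted olefin, so that alkyne oligomerisation or 7-endo closure takes over. The fallback is an intramolecular McMurry coupling that closes the same C5=C6 bond; it sets out from 7 and returns at 14. Nitrile 7 is treated with (1,3-dioxolan-2-ylmethyl)magnesium bromide (CuBr cat., THF, reflux; aqueous oxalic acid) to give (5R)-5-[(tert-butyldimethylsilyl)oxy]-1-(1,3-dioxolan-2-yl)-3,3,7-trimethyloct-7-en-2-one F1. Ozonolysis of the methallyl group (O3, CH2Cl2/MeOH, −78 °C; Me2S) gives (5S)-5-[(tert-butyldimethylsilyl)oxy]-1-(1,3-dioxolan-2-yl)-3,3-dimethyloctane-2,7-dione F2. Low-valent titanium (TiCl3(DME)1.5, Zn–Cu couple, DME, reflux, slow addition) couples the two ketone carbons to 2-{[(4R)-4-[(tert-butyldimethylsilyl)oxy]-2,6,6-trimethylcyclohex-1-en-1-yl]methyl}-1,3-dioxolane F3. PPTS in wet acetone then releases aldehyde 14.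

2. Step 11. Self-condensation of the enolisable vinyl ketone (Rauhut–Currier dimerisation) may outpace the aldol step. The fallback is a thiolate conjugate addition–aldol–sulfoxide elimination sequence; it sets out from 17 and returns at 19. Me2AlSPh (from AlMe3 and PhSH, CH2Cl2, −78 °C) adds to 17, and the aluminium enolate is trapped with anhydrous 18 to give 1-[(4R)-4-[(tert-butyldimethylsilyl)oxy]-2,6,6-trimethylcyclohex-1-en-1-yl]-4-hydroxy-5,5-dimethoxy-3-[(phenylsulfanyl)methyl]pentan-2-one F4. NaIO4 (MeOH/H2O) oxidises sulfur only, giving the corresponding 3-[(phenylsulfinyl)methyl]pentan-2-one F5. Thermal syn-elimination (toluene, CaCO3, 90 °C) then gives 19.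

3. Step 23. The ylide or the alkoxide may add in conjugate fashion to the enedione with loss of the allylic carboxylate, or the ester may be exchanged. The fallback joins the halves before the ester is in place; it sets out from 20 and returns at 35.
   - Silver-assisted hydrolysis of 20 (Ag2O, acetone/H2O) gives (3E)-1-[(4R)-4-[(tert-butyldimethylsilyl)oxy]-2,6,6-trimethylcyclohex-1-en-1-yl]-3-(hydroxymethyl)-5,5-dimethoxypent-3-en-2-one F6.
   - TBSCl/imidazole gives (3E)-3-{[(tert-butyldimethylsilyl)oxy]methyl}-1-[(4R)-4-[(tert-butyldimethylsilyl)oxy]-2,6,6-trimethylcyclohex-1-en-1-yl]-5,5-dimethoxypent-3-en-2-one F7.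
   - TESOTf/2,4,6-collidine (CH2Cl2, 0 °C; then H2O) cleaves only the acetal, giving (2E)-3-{[(tert-butyldimethylsilyl)oxy]methyl}-5-[(4R)-4-[(tert-butyldimethylsilyl)oxy]-2,6,6-trimethylcyclohex-1-en-1-yl]-4-oxopent-2-enal F8.
   - Wittig reaction with the ylide of 34 (LiHMDS, THF, −78 → 0 °C) gives 3,19-bis-O-(tert-butyldimethylsilyl)siphonaxanthin F9.
   - HF·pyridine (THF/pyridine, 0 °C) gives siphonaxanthin, (3R,3′R,6′R)-3,3′,19-trihydroxy-7,8-dihydro-β,ε-caroten-8-one F10.
   - Acylation of its only primary hydroxyl with 21 (2,4,6-trichlorobenzoyl chloride, Et3N, cat. DMAP, toluene, −20 °C) gives 35.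

**Further compounds**

F1 | step 6 | (5R)-5-[(tert-butyldimethylsilyl)oxy]-1-(1,3-dioxolan-2-yl)-3,3,7-trimethyloct-7-en-2-one | C=C(C)C[C@@H](O[Si](C)(C)C(C)(C)C)CC(C)(C)C(=O)CC1OCCO1
F2 | step 6 | (5S)-5-[(tert-butyldimethylsilyl)oxy]-1-(1,3-dioxolan-2-yl)-3,3-dimethyloctane-2,7-dione | CC(=O)C[C@@H](O[Si](C)(C)C(C)(C)C)CC(C)(C)C(=O)CC1OCCO1
F3 | step 6 | 2-{[(4R)-4-[(tert-butyldimethylsilyl)oxy]-2,6,6-trimethylcyclohex-1-en-1-yl]methyl}-1,3-dioxolane | C1COC(O1)CC1=C(C)C[C@@H](O[Si](C)(C)C(C)(C)C)CC1(C)C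
F4 | step 11 | 1-[(4R)-4-[(tert-butyldimethylsilyl)oxy]-2,6,6-trimethylcyclohex-1-en-1-yl]-4-hydroxy-5,5-dimethoxy-3-[(phenylsulfanyl)methyl]pentan-2-one | COC(OC)C(O)C(CSc1ccccc1)C(=O)CC1=C(C)C[C@@H](O[Si](C)(C)C(C)(C)C)CC1(C)C
F5 | step 11 | 1-[(4R)-4-[(tert-butyldimethylsilyl)oxy]-2,6,6-trimethylcyclohex-1-en-1-yl]-4-hydroxy-5,5-dimethoxy-3-[(phenylsulfinyl)methyl]pentan-2-one | COC(OC)C(O)C(CS(=O)c1ccccc1)C(=O)CC1=C(C)C[C@@H](O[Si](C)(C)C(C)(C)C)CC1(C)C
F6 | step 23 | (3E)-1-[(4R)-4-[(tert-butyldimethylsilyl)oxy]-2,6,6-trimethylcyclohex-1-en-1-yl]-3-(hydroxymethyl)-5,5-dimethoxypent-3-en-2-one | OC\C(=C/C(OC)OC)C(=O)CC1=C(C)C[C@@H](O[Si](C)(C)C(C)(C)C)CC1(C)C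
F7 | step 23 | (3E)-3-{[(tert-butyldimethylsilyl)oxy]methyl}-1-[(4R)-4-[(tert-butyldimethylsilyl)oxy]-2,6,6-trimethylcyclohex-1-en-1-yl]-5,5-dimethoxypent-3-en-2-one | CC(C)(C)[Si](C)(C)OC\C(=C/C(OC)OC)C(=O)CC1=C(C)C[C@@H](O[Si](C)(C)C(C)(C)C)CC1(C)C
F8 | step 23 | (2E)-3-{[(tert-butyldimethylsilyl)oxy]methyl}-5-[(4R)-4-[(tert-butyldimethylsilyl)oxy]-2,6,6-trimethylcyclohex-1-en-1-yl]-4-oxopent-2-enal | CC(C)(C)[Si](C)(C)OC\C(=C/C=O)C(=O)CC1=C(C)C[C@@H](O[Si](C)(C)C(C)(C)C)CC1(C)C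
F9 | step 23 | 3,19-bis-O-(tert-butyldimethylsilyl)siphonaxanthin | CC(C)(C)[Si](C)(C)OC\C(=C/C=C/C(C)=C/C=C/C=C(C)/C=C/C=C(C)/C=C/[C@H]1C(C)=C[C@H](O)CC1(C)C)C(=O)CC1=C(C)C[C@@H](O[Si](C)(C)C(C)(C)C)CC1(C)C
F10 | step 23 | siphonaxanthin, (3R,3′R,6′R)-3,3′,19-trihydroxy-7,8-dihydro-β,ε-caroten-8-one | OC\C(=C/C=C/C(C)=C/C=C/C=C(C)/C=C/C=C(C)/C=C/[C@H]1C(C)=C[C@H](O)CC1(C)C)C(=O)CC1=C(C)C[C@@H](O)CC1(C)C
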